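**Retrosynthetic overview**

1. The target is a 6,5'-linked pair of 2-phenethylchromones (unit A: 7-OH, joined at C6; unit B, primed: 8'-OH, joined at C5'). The strategy rests on benzene ring B: the biaryl carbon C5' and the hydroxylated C8' lie para across two bare CH positions (C6', C7'), the footprint of a 2-arylfuran whose ring oxygen becomes the C8' hydroxyl, while C4a' (acyl) and C8a' (heteroatom) map onto an acyl alkyne carrying a leaving group.
2. Last operations: cleavage of both O-methyl ethers; before that, pyranone B is closed at O1'–C8a' by copper-catalysed O-arylation of a 1,3-diketone grown from the C4a' acetyl group.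
3. Key disconnection: benzene ring B is cut at C5'–C4a' and C8'–C8a' into 6-(furan-2-yl)chromone 7 and 4-bromobut-3-yn-2-one 9 (Diels–Alder reaction, then acid isomerisation of the 7-oxanorbornadiene to the phenol).
4. Furylchromone 7 comes from Suzuki coupling of 6-bromo-7-methoxy-2-phenethylchromone 5, itself made by Claisen condensation and cyclodehydration from the bromoresacetophenone 1.
5. Order of ring formation: pyranone A (on the given benzene ring A), then benzene ring B, then pyranone B.

Key step: step 6

Assumption: the C6–C5' biaryl axis has only two non-hydrogen ortho substituents and is taken as freely rotating, so neither the target nor any intermediate has a stereogenic axis to control.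

**Route**

Step 1
Reactants: 1 1-(5-bromo-2,4-dihydroxyphenyl)ethanone
Product: 2 1-(5-bromo-2-hydroxy-4-methoxyphenyl)ethanone
Conditions: MeI (1.05 equiv), K2CO3 (1.1 equiv), acetone, reflux
Reagents that add atoms: iodomethane, CI
Why: Williamson etherification that should take only the 4-hydroxyl, because the 2-hydroxyl is tied up in a hydrogen bond to the acetyl carbonyl and is the less acidic and less nucleophilic of the two.

Step 2
Reactants: 2 1-(5-bromo-2-hydroxy-4-methoxyphenyl)ethanone; 3 ethyl 3-phenylpropanoate
Product: 4 1-(5-bromo-2-hydroxy-4-methoxyphenyl)-5-phenylpentane-1,3-dione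
Conditions: NaH (5 equiv), 3 (2.5 equiv), THF, reflux; then aq. HCl
Reagents that add atoms: none
Why: Crossed Claisen condensation in which the enolate of the phenoxide-bearing methyl ketone attacks the ester and irreversible deprotonation of the 1,3-diketone drives the equilibrium, the standard entry to 2-phenethylchromones from 2-hydroxyacetophenones.

Step 3
Reactants: 4 1-(5-bromo-2-hydroxy-4-methoxyphenyl)-5-phenylpentane-1,3-dione
Product: 5 6-bromo-7-methoxy-2-(2-phenylethyl)-4H-chromen-4-one
Conditions: conc. HCl (cat.), MeOH, reflux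
Reagents that add atoms: none
Why: Acid-catalysed cyclodehydration, the phenol adding to the distal carbonyl and water being lost to give the conjugated pyranone of unit A.

Step 4
Reactants: 5 6-bromo-7-methoxy-2-(2-phenylethyl)-4H-chromen-4-one; 6 furan-2-ylboronic acid
Product: 7 6-(furan-2-yl)-7-methoxy-2-(2-phenylethyl)-4H-chromen-4-one
Conditions: 6 (1.8 equiv), Pd(OAc)2 (3 mol %), SPhos (6 mol %), K3PO4, dioxane/H2O 4:1, 60 °C
Reagents that add atoms: none
Why: Suzuki–Miyaura coupling at the C6–Br bond, in which the electron-rich biarylphosphine should make coupling on zerovalent palladium faster than protodeboronation of the 2-furylboronic acid, which is used in excess.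

Step 5
Reactants: 8 but-3-yn-2-one
Product: 9 4-bromobut-3-yn-2-one
Conditions: N-bromosuccinimide (1.1 equiv), AgNO3 (10 mol %), acetone, rt, dark; used fresh as a stock solution
Reagents that add atoms: N-bromosuccinimide, O=C1CCC(=O)N1Br
Why: Silver-catalysed electrophilic bromination of a terminal alkyne through the silver acetylide, a standard preparation of 1-bromoalkynes that tolerates the conjugated ketone.

Step 6
Reactants: 7 6-(furan-2-yl)-7-methoxy-2-(2-phenylethyl)-4H-chromen-4-one; 9 4-bromobut-3-yn-2-one
Product: 11 6-(2-acetyl-3-bromo-4-hydroxyphenyl)-7-methoxy-2-(2-phenylethyl)-4H-chromen-4-one, via oxanorbornadiene adduct 10 (not isolated)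
Conditions: 9 (3 equiv), toluene, 70 °C, sealed; concentrate; then CF3CO2H, CH2Cl2, 0 °C to rt
Reagents that add atoms: none
Why: The furan of 7 (4π) adds across the triple bond of 9 (2π) in a concerted, asynchronous [4+2] closure of a six-membered carbocycle to give 7-oxanorbornadiene 10; acid then protonates the bridge oxygen, the C–O bond at the aryl-bearing bridgehead ionises, and loss of the proton from the remaining carbinol carbon aromatises the ring. The closest known chemistry is the Diels–Alder reaction of furans with 3-halopropiolates and haloalkynyl ketones followed by acid isomerisation of the oxanorbornadienes to ortho-halophenols. Regiochemistry in the cycloaddition is required and should follow frontier-orbital matching: the unsubstituted furan carbon, which has the larger HOMO coefficient in a 2-aryl furan, bonds to the bromine-bearing β-carbon of the ynone (larger LUMO coefficient), so the aryl-bearing carbon ends next to the acetyl-bearing carbon (future C5'–C4a'). Regiochemistry in the bridge opening is also required and is secured twice: cleavage at the aryl bridgehead gives a benzylic, doubly allylic cation with the acetyl group on a nodal carbon, whereas the other cleavage would place charge on the acetyl-bearing carbon and leave a carbinol carbon with no hydrogen to lose. The two bridgehead stereocentres of 10 form as a racemate and are erased on aromatisation, so 11 has none, and the chromone C2=C3 bond is too poor a 2π or 4π partner to interfere.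

Step 7
Reactants: 11 6-(2-acetyl-3-bromo-4-hydroxyphenyl)-7-methoxy-2-(2-phenylethyl)-4H-chromen-4-one
Product: 12 6-(2-acetyl-3-bromo-4-methoxyphenyl)-7-methoxy-2-(2-phenylethyl)-4H-chromen-4-one
Conditions: MeI (1.5 equiv), K2CO3 (2 equiv), DMF, rt
Reagents that add atoms: iodomethane, CI
Why: Williamson etherification of the only free phenol, with a carbonate base too weak to enolise the methyl ketone or to open the chromone.

Step 8
Reactants: 12 6-(2-acetyl-3-bromo-4-methoxyphenyl)-7-methoxy-2-(2-phenylethyl)-4H-chromen-4-one; 13 3-phenylpropanoyl chloride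
Product: 14 1-[2-bromo-3-methoxy-6-(7-methoxy-4-oxo-2-(2-phenylethyl)-4H-chromen-6-yl)phenyl]-5-phenylpentane-1,3-dione
Conditions: MgBr2·OEt2 (3 equiv), i-Pr2NEt (3.5 equiv), 13 (1.3 equiv), CH2Cl2, rt; then aq. HCl
Reagents that add atoms: none
Why: Direct C-acylation by soft enolisation, in which the magnesium-coordinated methyl ketone is deprotonated by the amine, the magnesium enolate is acylated at carbon and the product is held as a chelated magnesium diketonate, so no alkoxide or strong base meets the chromone, whose only acidic hydrogens are vinylogous.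

Step 9
Reactants: 14 1-[2-bromo-3-methoxy-6-(7-methoxy-4-oxo-2-(2-phenylethyl)-4H-chromen-6-yl)phenyl]-5-phenylpentane-1,3-dione
Product: 15 7,8'-dimethoxy-2,2'-bis(2-phenylethyl)-4H,4'H-[6,5'-bichromene]-4,4'-dione
Conditions: CuI (10 mol %), 1,10-phenanthroline (20 mol %), K2CO3 (2 equiv), DMF, 100 °C
Reagents that add atoms: none
Why: Intramolecular Ullmann-type O-arylation of the diketone enolate oxygen at the C8a'–Br bond, a known six-membered closure of 1-(2-bromoaryl)-1,3-diketones to chromones that is helped here by the ortho carbonyl and by the diketonate binding copper.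

Step 10
Reactants: 15 7,8'-dimethoxy-2,2'-bis(2-phenylethyl)-4H,4'H-[6,5'-bichromene]-4,4'-dione
Product: 16 7,8'-dihydroxy-2,2'-bis(2-phenylethyl)-4H,4'H-[6,5'-bichromene]-4,4'-dione
Conditions: BBr3 (10 equiv), CH2Cl2, −78 °C to rt; then MeOH, H2O
Reagents that add atoms: none
Why: Lewis-acid cleavage of both aryl methyl ethers (C7–OMe and C8'–OMe) by bromide attack on the boron-complexed O-methyl groups, with excess reagent to allow for coordination to the two pyranone carbonyls; the phenethyl chains and chromone rings are inert.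

**Compound list**

1 | 1-(5-bromo-2,4-dihydroxyphenyl)ethanone | CC(=O)c1cc(Br)c(O)cc1O | starting material
2 | 1-(5-bromo-2-hydroxy-4-methoxyphenyl)ethanone | CC(=O)c1cc(Br)c(OC)cc1O | intermediate
3 | ethyl 3-phenylpropanoate | CCOC(=O)CCc1ccccc1 | starting material
4 | 1-(5-bromo-2-hydroxy-4-methoxyphenyl)-5-phenylpentane-1,3-dione | O=C(CCc1ccccc1)CC(=O)c1cc(Br)c(OC)cc1O | intermediate
5 | 6-bromo-7-methoxy-2-(2-phenylethyl)-4H-chromen-4-one | COc1cc2oc(CCc3ccccc3)cc(=O)c2cc1Br | intermediate
6 | furan-2-ylboronic acid | OB(O)c1ccco1 | starting material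
7 | 6-(furan-2-yl)-7-methoxy-2-(2-phenylethyl)-4H-chromen-4-one | COc1cc2oc(CCc3ccccc3)cc(=O)c2cc1-c1ccco1 | intermediate
8 | but-3-yn-2-one | CC(=O)C#C | starting material
9 | 4-bromobut-3-yn-2-one | CC(=O)C#CBr | intermediate
10 | 6-(2-acetyl-3-bromo-7-oxabicyclo[2.2.1]hepta-2,5-dien-1-yl)-7-methoxy-2-(2-phenylethyl)-4H-chromen-4-one (racemic; one enantiomer drawn, relative configuration fixed by the bridge) | CC(=O)C1=C(Br)[C@@H]2C=C[C@]1(O2)c1cc2c(=O)cc(CCc3ccccc3)oc2cc1OC | intermediate
11 | 6-(2-acetyl-3-bromo-4-hydroxyphenyl)-7-methoxy-2-(2-phenylethyl)-4H-chromen-4-one | CC(=O)c1c(Br)c(O)ccc1-c1cc2c(=O)cc(CCc3ccccc3)oc2cc1OC | intermediate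
12 | 6-(2-acetyl-3-bromo-4-methoxyphenyl)-7-methoxy-2-(2-phenylethyl)-4H-chromen-4-one | CC(=O)c1c(Br)c(OC)ccc1-c1cc2c(=O)cc(CCc3ccccc3)oc2cc1OC | intermediate
13 | 3-phenylpropanoyl chloride | O=C(Cl)CCc1ccccc1 | starting material
14 | 1-[2-bromo-3-methoxy-6-(7-methoxy-4-oxo-2-(2-phenylethyl)-4H-chromen-6-yl)phenyl]-5-phenylpentane-1,3-dione | O=C(CCc1ccccc1)CC(=O)c1c(Br)c(OC)ccc1-c1cc2c(=O)cc(CCc3ccccc3)oc2cc1OC | intermediate
15 | 7,8'-dimethoxy-2,2'-bis(2-phenylethyl)-4H,4'H-[6,5'-bichromene]-4,4'-dione | COc1ccc(-c2cc3c(=O)cc(CCc4ccccc4)oc3cc2OC)c2c(=O)cc(CCc4ccccc4)oc12 | intermediate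
16 | 7,8'-dihydroxy-2,2'-bis(2-phenylethyl)-4H,4'H-[6,5'-bichromene]-4,4'-dione | O=c1cc(CCc2ccccc2)oc2cc(O)c(-c3ccc(O)c4oc(CCc5ccccc5)cc(=O)c34)cc12 | target

**Step count**

Total steps: 10. Longest linear sequence: 9 steps (1, 2, 3, 4, 6, 7, 8, 9, 10); step 5 is a one-step branch that supplies the dienophile.

**Steps most likely to fail, with fallbacks**

Step 6. The cycloaddition may be slow or may revert on heating, because the furan is conjugated to a hindered aryl group; the bromoynone may also oligomerise before it is consumed, and some of the wrong regioisomer may form. The fallback runs the same cycloaddition on parent furan and makes the biaryl bond afterwards by cross-coupling. It sets out from 9 (with furan) and from 5, and returns at 12.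
- Furan and 9 (excess furan, 40–60 °C) should give 1-(3-bromo-7-oxabicyclo[2.2.1]hepta-2,5-dien-2-yl)ethanone F1.
- CF3CO2H in CH2Cl2 should open the bridge at the bridgehead next to the acetyl-bearing carbon, so that no charge sits on that carbon, giving 1-(2-bromo-3-hydroxyphenyl)ethanone F2.
- O-Methylation (MeI, K2CO3, DMF) gives 1-(2-bromo-3-methoxyphenyl)ethanone F3.
- Iodination para to the methoxy group (N-iodosuccinimide, CF3CO2H, MeCN, rt) gives 1-(2-bromo-6-iodo-3-methoxyphenyl)ethanone F4.
- In parallel, Miyaura borylation of 5 (bis(pinacolato)diboron, Pd(dppf)Cl2, KOAc, dioxane, 90 °C) gives 7-methoxy-2-(2-phenylethyl)-6-(4,4,5,5-tetramethyl-1,3,2-dioxaborolan-2-yl)-4H-chromen-4-one F5.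
- Suzuki coupling of F5 with F4 (Pd(dppf)Cl2, K3PO4, dioxane/H2O, 60 °C) should take place at the C–I bond, ahead of the doubly flanked C–Br bond, and gives 12, which continues at step 8.

Step 8. The amine may also deprotonate the vinylogous CH2 of the phenethyl chain on chromone A, giving acylation at the wrong carbon; O-acylation of the enolate or ketene formation from the acid chloride may compete as well. The fallback makes the C–C bond by aldol addition and sets the oxidation level afterwards. It sets out from 12 and returns at 14.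
- Kinetic deprotonation of the methyl ketone (LDA, 1.05 equiv, THF, −78 °C) and addition of 3-phenylpropanal should give racemic 1-[2-bromo-3-methoxy-6-(7-methoxy-4-oxo-2-(2-phenylethyl)-4H-chromen-6-yl)phenyl]-3-hydroxy-5-phenylpentan-1-one F6. The aldehyde is trapped at low temperature with a single equivalent of base.
- Dess–Martin periodinane (NaHCO3, CH2Cl2, rt) oxidises the carbinol to the 1,3-diketone 14, which continues at step 9.

Step 9. Oxidative addition at a bromide flanked by an acyl and a methoxy group may be slow, so that hydrodebromination or retro-Claisen cleavage of the diketone takes over on prolonged heating with base. The fallback puts the oxygen on C8a' first and closes pyranone B at O1'–C2' by cyclodehydration instead of by O-arylation. It sets out from 12 and returns at 15.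
- Palladium-catalysed coupling of 12 with (E)-benzaldoxime as a hydroxide surrogate (Pd2(dba)3, t-BuBrettPhos, Cs2CO3, DMF, 80 °C) gives 6-[2-acetyl-3-(benzylideneaminooxy)-4-methoxyphenyl]-7-methoxy-2-(2-phenylethyl)-4H-chromen-4-one F7.
- F7 loses benzonitrile in the flask to give 6-(2-acetyl-3-hydroxy-4-methoxyphenyl)-7-methoxy-2-(2-phenylethyl)-4H-chromen-4-one F8.
- Acylation with 13 (pyridine, CH2Cl2) gives 2-acetyl-6-methoxy-3-[7-methoxy-4-oxo-2-(2-phenylethyl)-4H-chromen-6-yl]phenyl 3-phenylpropanoate F9.
- Baker–Venkataraman acyl migration (KOt-Bu, THF, 0 °C) gives 1-[2-hydroxy-3-methoxy-6-(7-methoxy-4-oxo-2-(2-phenylethyl)-4H-chromen-6-yl)phenyl]-5-phenylpentane-1,3-dione F10.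
- HCl in MeOH at reflux closes the pyranone to 15, and would reclose pyranone A should base have opened it; 15 continues at step 10.

Further compounds
F1 | step 6 | 1-(3-bromo-7-oxabicyclo[2.2.1]hepta-2,5-dien-2-yl)ethanone (racemic; one enantiomer drawn) | CC(=O)C1=C(Br)[C@@H]2C=C[C@H]1O2
F2 | step 6 | 1-(2-bromo-3-hydroxyphenyl)ethanone | CC(=O)c1cccc(O)c1Br
F3 | step 6 | 1-(2-bromo-3-methoxyphenyl)ethanone | CC(=O)c1cccc(OC)c1Br
F4 | step 6 | 1-(2-bromo-6-iodo-3-methoxyphenyl)ethanone | CC(=O)c1c(I)ccc(OC)c1Br
F5 | step 6 | 7-methoxy-2-(2-phenylethyl)-6-(4,4,5,5-tetramethyl-1,3,2-dioxaborolan-2-yl)-4H-chromen-4-one | COc1cc2oc(CCc3ccccc3)cc(=O)c2cc1B1OC(C)(C)C(C)(C)O1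
F6 | step 8 | 1-[2-bromo-3-methoxy-6-(7-methoxy-4-oxo-2-(2-phenylethyl)-4H-chromen-6-yl)phenyl]-3-hydroxy-5-phenylpentan-1-one (racemic) | OC(CCc1ccccc1)CC(=O)c1c(Br)c(OC)ccc1-c1cc2c(=O)cc(CCc3ccccc3)oc2cc1OC
F7 | step 9 | 6-[2-acetyl-3-(benzylideneaminooxy)-4-methoxyphenyl]-7-methoxy-2-(2-phenylethyl)-4H-chromen-4-one (E oxime ether) | CC(=O)c1c(O/N=C/c2ccccc2)c(OC)ccc1-c1cc2c(=O)cc(CCc3ccccc3)oc2cc1OC
F8 | step 9 | 6-(2-acetyl-3-hydroxy-4-methoxyphenyl)-7-methoxy-2-(2-phenylethyl)-4H-chromen-4-one | CC(=O)c1c(O)c(OC)ccc1-c1cc2c(=O)cc(CCc3ccccc3)oc2cc1OC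
F9 | step 9 | 2-acetyl-6-methoxy-3-[7-methoxy-4-oxo-2-(2-phenylethyl)-4H-chromen-6-yl]phenyl 3-phenylpropanoate | CC(=O)c1c(OC(=O)CCc2ccccc2)c(OC)ccc1-c1cc2c(=O)cc(CCc3ccccc3)oc2cc1OC
F10 | step 9 | 1-[2-hydroxy-3-methoxy-6-(7-methoxy-4-oxo-2-(2-phenylethyl)-4H-chromen-6-yl)phenyl]-5-phenylpentane-1,3-dione | O=C(CCc1ccccc1)CC(=O)c1c(O)c(OC)ccc1-c1cc2c(=O)cc(CCc3ccccc3)oc2cc1OC
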